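**Retrosynthetic overview**
1. The two imide C–N bonds are cut first: target ⇒ cyclobutane-1,3-dicarbonyl dichloride + 2 × 5,6-dihydropyridin-2(1H)-one (both lactam rings are bought intact).
2. Dichloride ⇒ α-truxillic-type diacid (functional-group interconversion).
3. Diacid ⇒ head-to-tail [2+2] photodimer of two molecules of (E)-3,4,5-trimethoxycinnamic acid. The cyclobutane is the only ring built (step 1), with all four stereocentres set at once.

Assumption: the target SMILES has an inversion centre (the two aryl groups trans to each other, the two acyl groups trans to each other, the α-truxillic pattern), so it is an achiral meso compound; "single enantiomer" is read as this single diastereomer and no absolute stereocontrol is needed.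

**Step 1**
Reactants: 1 (E)-3-(3,4,5-trimethoxyphenyl)prop-2-enoic acid (3,4,5-trimethoxycinnamic acid), two molecules
Product: 2 (1α,2α,3β,4β)-2,4-bis(3,4,5-trimethoxyphenyl)cyclobutane-1,3-dicarboxylic acid (α-truxillic-type, centrosymmetric)
Conditions: powdered crystals of 1 (recrystallised from EtOH–H2O), stirred suspension in H2O, hν (medium-pressure Hg, Pyrex, λ > 300 nm), rt, regrind periodically; recrystallise
Reagents that add atoms: none
Why: Topochemical solid-state [2+2] photodimerisation (Schmidt α-type packing): centrosymmetric hydrogen-bonded acid pairs stack antiparallel with the C=C bonds about 4 Å apart, so suprafacial head-to-tail cycloaddition keeps the trans Ar/CO2H relationship of each E-alkene, makes the two new ring bonds with cis Ar/CO2H, and so sets all four stereocentres of the meso core in one event.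

**Step 2**
Reactants: 2 (1α,2α,3β,4β)-2,4-bis(3,4,5-trimethoxyphenyl)cyclobutane-1,3-dicarboxylic acid
Product: 3 (1α,2α,3β,4β)-2,4-bis(3,4,5-trimethoxyphenyl)cyclobutane-1,3-dicarbonyl dichloride
Conditions: (COCl)2 (3 equiv), DMF (cat.), CH2Cl2, 0 °C → rt; concentrate, use crude
Reagents that add atoms: oxalyl chloride, O=C(Cl)C(=O)Cl
Why: DMF-catalysed (Vilsmeier-type) acyl chloride formation is base-free, so the α-carbons are not enolised and the configuration of 2 is carried over unchanged, while the trimethoxyaryl rings are inert in the absence of a Lewis acid.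

**Step 3**
Reactants: 3 (1α,2α,3β,4β)-2,4-bis(3,4,5-trimethoxyphenyl)cyclobutane-1,3-dicarbonyl dichloride; 4 5,6-dihydropyridin-2(1H)-one (2.2 equiv)
Product: 6 piplartine-dimer A, via lithium lactamide 5 (not isolated)
Conditions: 4, LiHMDS (2.2 equiv), THF, −78 °C, 30 min; then 3 in THF, −78 → −20 °C; aq NH4Cl
Reagents that add atoms: none
Why: N-acylation of a preformed lithium lactamide (nucleophilic acyl substitution, the standard way to make piplartine-type imides) is fast at −78 °C and outruns deprotonation of the hindered cyclobutane C–H, no new stereocentre is formed, and the only reachable epimer is the more congested cis acyl–aryl–acyl isomer, so the α-truxillic configuration should persist.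

**Compound list**
1 | (E)-3-(3,4,5-trimethoxyphenyl)prop-2-enoic acid | COc1cc(/C=C/C(=O)O)cc(OC)c1OC | starting material
2 | (1α,2α,3β,4β)-2,4-bis(3,4,5-trimethoxyphenyl)cyclobutane-1,3-dicarboxylic acid (meso) | COc1cc([C@H]2[C@H](C(=O)O)[C@H](c3cc(OC)c(OC)c(OC)c3)[C@H]2C(=O)O)cc(OC)c1OC | intermediate
3 | (1α,2α,3β,4β)-2,4-bis(3,4,5-trimethoxyphenyl)cyclobutane-1,3-dicarbonyl dichloride (meso) | COc1cc([C@H]2[C@H](C(=O)Cl)[C@H](c3cc(OC)c(OC)c(OC)c3)[C@H]2C(=O)Cl)cc(OC)c1OC | intermediate
4 | 5,6-dihydropyridin-2(1H)-one | O=C1C=CCCN1 | starting material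
5 | lithium 2-oxo-5,6-dihydro-2H-pyridin-1-ide (N-lithio derivative of 4) | [Li]N1CCC=CC1=O | intermediate
6 | piplartine-dimer A, 1,1'-{[(1α,2α,3β,4β)-2,4-bis(3,4,5-trimethoxyphenyl)cyclobutane-1,3-diyl]dicarbonyl}bis(5,6-dihydropyridin-2(1H)-one) (meso) | COc1cc([C@H]2[C@H](C(=O)N3CCC=CC3=O)[C@H](c3cc(OC)c(OC)c(OC)c3)[C@H]2C(=O)N2CCC=CC2=O)cc(OC)c1OC | target

**Total step count:** 3
**Longest linear sequence:** 3 steps (1 → 2 → 3 → 6)

**Steps most likely to fail, with fallbacks**

Step 1 (highest risk). Solid-state photoreactivity depends on the crystal form; I have not confirmed that crystalline 1 packs in the photoactive head-to-tail mode, and the out-of-plane 4-methoxy group may prevent the close stacking, leaving 1 photoinert or giving a head-to-head dimer. The fallback replaces crystal control by a Lewis-acid-complexed photodimerisation in solution. It sets out from 1: Fischer esterification (MeOH, cat. H2SO4, reflux) gives methyl (E)-3-(3,4,5-trimethoxyphenyl)prop-2-enoate F1. Irradiation of F1 in CH2Cl2 with BF3·OEt2 (0.5 equiv, Pyrex, rt) excites the ester–BF3 complex, which adds to a ground-state ester in a head-to-tail donor–acceptor pair to give dimethyl (1α,2α,3β,4β)-2,4-bis(3,4,5-trimethoxyphenyl)cyclobutane-1,3-dicarboxylate F2, crystallised away from Z-ester and minor dimers. Saponification (LiOH, THF–MeOH–H2O, 50 °C) comes back to the route at 2.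

Step 3 (second). The double N-acylation of a hindered bis-electrophile may stall at the mono-imide, or the lactamide may add in conjugate fashion to the product enone. The fallback reverses the order of events so that the imide is made on an unhindered monomer and the cyclobutane is closed last. It sets out from 1: (COCl)2, cat. DMF, CH2Cl2 gives (E)-3-(3,4,5-trimethoxyphenyl)prop-2-enoyl chloride F4, which acylates lithium lactamide 5 (from 4, THF, −78 °C) to piplartine (piperlongumine) F5. Irradiation of crystalline F5 (λ > 300 nm, solid state) effects the head-to-tail [2+2] dimerisation and comes back to the route at 6.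

Step 2 (third). The acid chloride is highly electrophilic and sits cis to an electron-rich aryl group, so intramolecular Friedel–Crafts acylation or hydrolysis on handling can erode it. The fallback avoids the acyl chloride and uses an isolable active ester. It sets out from 2: EDC·HCl, pentafluorophenol, cat. DMAP, CH2Cl2, rt gives bis(pentafluorophenyl) (1α,2α,3β,4β)-2,4-bis(3,4,5-trimethoxyphenyl)cyclobutane-1,3-dicarboxylate F3, which can be chromatographed and does not acylate arenes. Adding F3 to lithium lactamide 5 (THF, −78 → 0 °C) comes back to the route at 6, bypassing 3.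

**Further compounds**
F1 | step 1 | methyl (E)-3-(3,4,5-trimethoxyphenyl)prop-2-enoate | COC(=O)/C=C/c1cc(OC)c(OC)c(OC)c1
F2 | step 1 | dimethyl (1α,2α,3β,4β)-2,4-bis(3,4,5-trimethoxyphenyl)cyclobutane-1,3-dicarboxylate | COc1cc([C@H]2[C@H](C(=O)OC)[C@H](c3cc(OC)c(OC)c(OC)c3)[C@H]2C(=O)OC)cc(OC)c1OC
F3 | step 2 | bis(pentafluorophenyl) (1α,2α,3β,4β)-2,4-bis(3,4,5-trimethoxyphenyl)cyclobutane-1,3-dicarboxylate | COc1cc([C@H]2[C@H](C(=O)Oc3c(F)c(F)c(F)c(F)c3F)[C@H](c3cc(OC)c(OC)c(OC)c3)[C@H]2C(=O)Oc2c(F)c(F)c(F)c(F)c2F)cc(OC)c1OC
F4 | step 3 | (E)-3-(3,4,5-trimethoxyphenyl)prop-2-enoyl chloride | COc1cc(/C=C/C(=O)Cl)cc(OC)c1OC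
F5 | step 3 | piplartine (piperlongumine), 1-[(E)-3-(3,4,5-trimethoxyphenyl)prop-2-enoyl]-5,6-dihydropyridin-2(1H)-one | COc1cc(/C=C/C(=O)N2CCC=CC2=O)cc(OC)c1OC
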